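**Retrosynthetic overview**

- The target comes from late α-methylenation of the cis-fused lactone, after one double Mitsunobu esterification with isobutyric acid (inversion at C4) of a diol made by ozonolysis and Luche reduction of a bicyclic enone-lactone.
- The enone-lactone comes from intramolecular aldol condensation of a 1,5-diketone (C5=C6 bond); the ring fixes the tetrasubstituted alkene geometry and C3a settles to the cis fusion.
- The 1,5-diketone comes from the key step: a Stetter union of (S)-citronellal, whose CHO carbon becomes C4 as an acyl anion equivalent, with the electrophilic β-carbon (C3a) of a chiral butenolide.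
- The butenolide comes from asymmetric propiolate addition to a ketal-protected acetoacetaldehyde, then semihydrogenation and lactonisation.
- Ring order: γ-lactone first (step 3), cyclohexene second (step 5).

Assumption: the core is numbered as a 1-benzofuran-2-one (O1, C2, C3, C3a, C4 to C7, C7a), and (S,S)-ProPhenol is taken as the ligand antipode that gives the (R)-carbinol in step 2.

**Route**

Step 1
Reactants: 1 ethyl 2-(2-methyl-1,3-dioxolan-2-yl)acetate
Product: 2 2-(2-methyl-1,3-dioxolan-2-yl)acetaldehyde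
Conditions: i-Bu2AlH (1.05 equiv), CH2Cl2, −78 °C
Reagents that add atoms: none
Why: Partial ester reduction with i-Bu2AlH stops at the aldehyde because the tetrahedral aluminium hemiacetal is stable at −78 °C; no stereocenter is formed.

Step 2
Reactants: 2 2-(2-methyl-1,3-dioxolan-2-yl)acetaldehyde; 3 methyl propiolate
Product: 4 methyl (4R)-4-hydroxy-5-(2-methyl-1,3-dioxolan-2-yl)pent-2-ynoate
Conditions: Me2Zn (3 equiv), (S,S)-ProPhenol (20 mol%), Ph3P=O (40 mol%), PhMe, 4 °C
Reagents that add atoms: none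
Why: Trost ProPhenol dinuclear zinc asymmetric alkynylation adds the zinc propiolate to one aldehyde face and sets the future C7a as (R).

Step 3
Reactants: 4 methyl (4R)-4-hydroxy-5-(2-methyl-1,3-dioxolan-2-yl)pent-2-ynoate
Product: 6 (5R)-5-[(2-methyl-1,3-dioxolan-2-yl)methyl]furan-2(5H)-one, via Z-hydroxy enoate 5 (not isolated)
Conditions: H2 (1 atm), Pd/CaCO3 poisoned with Pb(OAc)2, quinoline, EtOAc, rt; then PPTS (cat.), CH2Cl2, rt
Reagents that add atoms: none
Why: Lindlar syn-semihydrogenation gives the Z-enoate, whose γ-hydroxyl lactonises to the butenolide under anhydrous mild acid that leaves the ketal and C7a untouched.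

Step 4
Reactants: 6 (5R)-5-[(2-methyl-1,3-dioxolan-2-yl)methyl]furan-2(5H)-one; 7 (3S)-3,7-dimethyloct-6-enal ((S)-citronellal)
Product: 8 (4S,5R)-4-[(3S)-3,7-dimethyloct-6-enoyl]-5-[(2-methyl-1,3-dioxolan-2-yl)methyl]oxolan-2-one
Conditions: 7 (2 equiv), 3-benzyl-5-(2-hydroxyethyl)-4-methylthiazolium chloride (20 mol%), Et3N (30 mol%), 1,4-dioxane, 70 °C
Reagents that add atoms: none
Why: Stetter reaction, in which the Breslow intermediate of citronellal acts as an acyl anion and adds 1,4 to the cis-locked butenolide, joining the aldehyde carbon (C4) to the enoate β-carbon (C3a) anti to the C7a substituent; the side-chain stereocenter is β to the new ketone and cannot epimerise.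

Step 5
Reactants: 8 (4S,5R)-4-[(3S)-3,7-dimethyloct-6-enoyl]-5-[(2-methyl-1,3-dioxolan-2-yl)methyl]oxolan-2-one
Product: 10 (3aR,7aR)-6-methyl-5-[(2S)-6-methylhept-5-en-2-yl]-3,3a,7,7a-tetrahydro-1-benzofuran-2,4-dione, via diketone 9 (not isolated)
Conditions: 2 M HCl, THF, rt; then TsOH·H2O (20 mol%), PhMe, 70 °C
Reagents that add atoms: none
Why: After ketal hydrolysis, acid-catalysed intramolecular aldol condensation (Robinson-type closure) joins the C5 enol of the C4 ketone to the methyl ketone C6 and dehydrates to the tetrasubstituted enone, while C3a, now α to the ketone, equilibrates through the enol to the less strained cis-fused lactone and is thereby set relative to C7a.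

Step 6
Reactants: 10 (3aR,7aR)-6-methyl-5-[(2S)-6-methylhept-5-en-2-yl]-3,3a,7,7a-tetrahydro-1-benzofuran-2,4-dione
Product: 12 (3aS,4R,7aR)-4-hydroxy-5-[(2S)-5-hydroxypentan-2-yl]-6-methyl-3a,4,7,7a-tetrahydro-1-benzofuran-2(3H)-one, via keto aldehyde 11 (not isolated)
Conditions: O3 (1 equiv), CH2Cl2/MeOH, −78 °C; then NaBH4, CeCl3·7H2O, −78 to 0 °C
Reagents that add atoms: ozone, [O-][O+]=O
Why: Ozonolysis cleaves only the electron-rich trisubstituted alkene (the enone C=C is deactivated), and in-situ Luche 1,2-reduction reduces the aldehyde and delivers hydride to the C4 ketone from the convex face opposite the lactone, giving the 4R alcohol (OH cis to the lactone).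

Step 7
Reactants: 12 (3aS,4R,7aR)-4-hydroxy-5-[(2S)-5-hydroxypentan-2-yl]-6-methyl-3a,4,7,7a-tetrahydro-1-benzofuran-2(3H)-one
Product: 13 (3aR,4S,7aR)-6-methyl-5-[(2S)-5-(2-methylpropanoyloxy)pentan-2-yl]-2-oxo-2,3,3a,4,7,7a-hexahydro-1-benzofuran-4-yl 2-methylpropanoate
Conditions: i-PrCO2H (3 equiv), PPh3 (3 equiv), DIAD (3 equiv), THF, 0 °C to rt
Reagents that add atoms: isobutyric acid, CC(C)C(=O)O
Why: Double Mitsunobu esterification acylates the primary alcohol and displaces the activated allylic C4 oxygen by SN2 with isobutyrate entering from the open convex face, inverting C4 to the required 4S (ester trans to the lactone).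

Step 8
Reactants: 13 (3aR,4S,7aR)-6-methyl-5-[(2S)-5-(2-methylpropanoyloxy)pentan-2-yl]-2-oxo-2,3,3a,4,7,7a-hexahydro-1-benzofuran-4-yl 2-methylpropanoate
Product: 16 (3aR,4S,7aR)-6-methyl-3-methylidene-5-[(2S)-5-(2-methylpropanoyloxy)pentan-2-yl]-2-oxo-2,3,3a,4,7,7a-hexahydro-1-benzofuran-4-yl 2-methylpropanoate, via Mannich base 14 (not isolated), via ammonium iodide 15 (not isolated)
Conditions: LiN(SiMe3)2 (1.05 equiv), THF, −78 °C; Me2N=CH2 I, −78 °C to rt; then MeI; then NaHCO3 (aq), CH2Cl2, rt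
Reagents that add atoms: N,N-dimethylmethylideneammonium iodide (Eschenmoser's salt), C=[N+](C)C.[I-]
Why: Kinetic enolisation of the lactone CH2 (more acidic and less hindered than the tertiary isobutyrate α-CH) and a Mannich reaction with the iminium salt, followed by N-methylation and base-induced β-elimination, gives the exocyclic methylene; C3 becomes sp2 and no existing stereocenter is touched.

**Compound list**

1 | ethyl 2-(2-methyl-1,3-dioxolan-2-yl)acetate | CCOC(=O)CC1(C)OCCO1 | starting material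
2 | 2-(2-methyl-1,3-dioxolan-2-yl)acetaldehyde | O=CCC1(C)OCCO1 | intermediate
3 | methyl propiolate | C#CC(=O)OC | starting material
4 | methyl (4R)-4-hydroxy-5-(2-methyl-1,3-dioxolan-2-yl)pent-2-ynoate | COC(=O)C#C[C@H](O)CC1(C)OCCO1 | intermediate
5 | methyl (2Z,4R)-4-hydroxy-5-(2-methyl-1,3-dioxolan-2-yl)pent-2-enoate | COC(=O)/C=C\[C@H](O)CC1(C)OCCO1 | intermediate
6 | (5R)-5-[(2-methyl-1,3-dioxolan-2-yl)methyl]furan-2(5H)-one | O=C1C=C[C@@H](CC2(C)OCCO2)O1 | intermediate
7 | (3S)-3,7-dimethyloct-6-enal ((S)-citronellal) | O=CC[C@@H](C)CCC=C(C)C | starting material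
8 | (4S,5R)-4-[(3S)-3,7-dimethyloct-6-enoyl]-5-[(2-methyl-1,3-dioxolan-2-yl)methyl]oxolan-2-one | O=C1C[C@H](C(=O)C[C@@H](C)CCC=C(C)C)[C@@H](CC2(C)OCCO2)O1 | intermediate
9 | (4S,5R)-4-[(3S)-3,7-dimethyloct-6-enoyl]-5-(2-oxopropyl)oxolan-2-one | O=C1C[C@H](C(=O)C[C@@H](C)CCC=C(C)C)[C@@H](CC(C)=O)O1 | intermediate
10 | (3aR,7aR)-6-methyl-5-[(2S)-6-methylhept-5-en-2-yl]-3,3a,7,7a-tetrahydro-1-benzofuran-2,4-dione | O=C1C[C@H]2C(=O)C([C@@H](C)CCC=C(C)C)=C(C)C[C@H]2O1 | intermediate
11 | (4S)-4-[(3aR,7aR)-6-methyl-2,4-dioxo-2,3,3a,4,7,7a-hexahydro-1-benzofuran-5-yl]pentanal | O=C1C[C@H]2C(=O)C([C@@H](C)CCC=O)=C(C)C[C@H]2O1 | intermediate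
12 | (3aS,4R,7aR)-4-hydroxy-5-[(2S)-5-hydroxypentan-2-yl]-6-methyl-3a,4,7,7a-tetrahydro-1-benzofuran-2(3H)-one | O=C1C[C@H]2[C@@H](O)C([C@@H](C)CCCO)=C(C)C[C@H]2O1 | intermediate
13 | (3aR,4S,7aR)-6-methyl-5-[(2S)-5-(2-methylpropanoyloxy)pentan-2-yl]-2-oxo-2,3,3a,4,7,7a-hexahydro-1-benzofuran-4-yl 2-methylpropanoate | O=C1C[C@H]2[C@H](OC(=O)C(C)C)C([C@@H](C)CCCOC(=O)C(C)C)=C(C)C[C@H]2O1 | intermediate
14 | (3aR,4S,7aR)-3-[(dimethylamino)methyl]-6-methyl-5-[(2S)-5-(2-methylpropanoyloxy)pentan-2-yl]-2-oxo-2,3,3a,4,7,7a-hexahydro-1-benzofuran-4-yl 2-methylpropanoate (C3 epimers) | O=C1C(CN(C)C)[C@H]2[C@H](OC(=O)C(C)C)C([C@@H](C)CCCOC(=O)C(C)C)=C(C)C[C@H]2O1 | intermediate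
15 | {(3aR,4S,7aR)-6-methyl-4-(2-methylpropanoyloxy)-5-[(2S)-5-(2-methylpropanoyloxy)pentan-2-yl]-2-oxo-2,3,3a,4,7,7a-hexahydro-1-benzofuran-3-yl}-N,N,N-trimethylmethanaminium iodide (C3 epimers) | O=C1C(C[N+](C)(C)C)[C@H]2[C@H](OC(=O)C(C)C)C([C@@H](C)CCCOC(=O)C(C)C)=C(C)C[C@H]2O1.[I-] | intermediate
16 | (3aR,4S,7aR)-6-methyl-3-methylidene-5-[(2S)-5-(2-methylpropanoyloxy)pentan-2-yl]-2-oxo-2,3,3a,4,7,7a-hexahydro-1-benzofuran-4-yl 2-methylpropanoate | C=C1C(=O)O[C@@H]2CC(C)=C([C@@H](C)CCCOC(=O)C(C)C)[C@@H](OC(=O)C(C)C)[C@H]12 | target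

**Step count and risks**

Total steps: 8. Longest linear sequence: 8 (1 to 16); 3 and 7 enter as purchased.

The three steps most likely to fail:

1. Step 4 (Stetter). A γ-substituted butenolide is a sluggish acceptor for an aliphatic Breslow intermediate. Acyloin formation from 7, amine-induced γ-deprotonation of 6 (erosion of C7a) and β-elimination of the lactone oxygen from 8 all compete. Fallback, setting out from 7 and coming back at 8: use a stoichiometric dithiane acyl anion at low temperature. Aldehyde 7 with propane-1,3-dithiol and catalytic I2 (CHCl3, rt, mild enough to avoid the carbonyl-ene cyclisation of citronellal) gives 2-[(2S)-2,6-dimethylhept-5-en-1-yl]-1,3-dithiane F1. Deprotonation with n-BuLi (THF, −30 °C) and addition of butenolide 6 at −78 °C in THF/DMPU gives the trans conjugate adduct (4S,5R)-4-{2-[(2S)-2,6-dimethylhept-5-en-1-yl]-1,3-dithian-2-yl}-5-[(2-methyl-1,3-dioxolan-2-yl)methyl]oxolan-2-one F2. Alkylative hydrolysis (MeI, CaCO3, aqueous MeCN) unmasks the ketone and returns to 8.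

2. Step 5 (aldol condensation). Both ketones of 9 are β to the lactone oxygen, so enolisation can expel the carboxylate (ring opening, and from 10 aromatisation to a phenol) faster than the aldol closes. The cis preference at C3a also rests on equilibration through the same enol. Fallback, setting out from 4 and coming back at 10: carry the C7a oxygen as a silyl ether (a poor leaving group) through the aldol and close the lactone afterwards.
   - Compound 4 with TBDPSCl and imidazole gives methyl (4R)-4-[(tert-butyldiphenylsilyl)oxy]-5-(2-methyl-1,3-dioxolan-2-yl)pent-2-ynoate F3.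
   - Lindlar semihydrogenation as in step 3 gives methyl (2Z,4R)-4-[(tert-butyldiphenylsilyl)oxy]-5-(2-methyl-1,3-dioxolan-2-yl)pent-2-enoate F4.
   - A Stetter reaction with 7 under the step 4 conditions gives methyl (4R)-4-[(tert-butyldiphenylsilyl)oxy]-3-[(3S)-3,7-dimethyloct-6-enoyl]-5-(2-methyl-1,3-dioxolan-2-yl)pentanoate F5.
   - The acid sequence of step 5 gives methyl 2-[(6R)-6-[(tert-butyldiphenylsilyl)oxy]-4-methyl-3-[(2S)-6-methylhept-5-en-2-yl]-2-oxocyclohex-3-en-1-yl]acetate F6.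
   - HF·pyridine (THF, rt) frees the C7a hydroxyl, which lactonises onto the methyl ester while C3a equilibrates through the enol; the cis isomer is drained into 10.

3. Step 7 (Mitsunobu inversion at C4). The allylic alcohol is flanked by a tetrasubstituted alkene; E2 loss toward a diene, retention through an acyloxyphosphonium, or prior translactonisation of the all-cis diol 12 could intervene. Fallback, setting out from 10 and coming back at 13: set C4 directly by reagent control and acylate with retention. Reduction of 10 with (R)-2-methyl-CBS-oxazaborolidine and catecholborane (PhMe, −78 °C) delivers hydride to the lactone-side face and gives (3aS,4S,7aR)-4-hydroxy-6-methyl-5-[(2S)-6-methylhept-5-en-2-yl]-3a,4,7,7a-tetrahydro-1-benzofuran-2(3H)-one F7. Ozonolysis with NaBH4 work-up as in step 6 gives (3aS,4S,7aR)-4-hydroxy-5-[(2S)-5-hydroxypentan-2-yl]-6-methyl-3a,4,7,7a-tetrahydro-1-benzofuran-2(3H)-one F8. Isobutyric anhydride with DMAP and Et3N (CH2Cl2, rt) acylates both hydroxyls and returns to 13.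

**Further compounds**

F1 | step 4 | 2-[(2S)-2,6-dimethylhept-5-en-1-yl]-1,3-dithiane | S1CCCSC1C[C@@H](C)CCC=C(C)C
F2 | step 4 | (4S,5R)-4-{2-[(2S)-2,6-dimethylhept-5-en-1-yl]-1,3-dithian-2-yl}-5-[(2-methyl-1,3-dioxolan-2-yl)methyl]oxolan-2-one | O=C1C[C@H](C2(C[C@@H](C)CCC=C(C)C)SCCCS2)[C@@H](CC2(C)OCCO2)O1
F3 | step 5 | methyl (4R)-4-[(tert-butyldiphenylsilyl)oxy]-5-(2-methyl-1,3-dioxolan-2-yl)pent-2-ynoate | COC(=O)C#C[C@H](O[Si](c1ccccc1)(c1ccccc1)C(C)(C)C)CC1(C)OCCO1
F4 | step 5 | methyl (2Z,4R)-4-[(tert-butyldiphenylsilyl)oxy]-5-(2-methyl-1,3-dioxolan-2-yl)pent-2-enoate | COC(=O)/C=C\[C@H](O[Si](c1ccccc1)(c1ccccc1)C(C)(C)C)CC1(C)OCCO1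
F5 | step 5 | methyl (4R)-4-[(tert-butyldiphenylsilyl)oxy]-3-[(3S)-3,7-dimethyloct-6-enoyl]-5-(2-methyl-1,3-dioxolan-2-yl)pentanoate (C3 epimers) | COC(=O)CC(C(=O)C[C@@H](C)CCC=C(C)C)[C@H](O[Si](c1ccccc1)(c1ccccc1)C(C)(C)C)CC1(C)OCCO1
F6 | step 5 | methyl 2-[(6R)-6-[(tert-butyldiphenylsilyl)oxy]-4-methyl-3-[(2S)-6-methylhept-5-en-2-yl]-2-oxocyclohex-3-en-1-yl]acetate (C1 epimers) | COC(=O)CC1C(=O)C([C@@H](C)CCC=C(C)C)=C(C)C[C@H]1O[Si](c1ccccc1)(c1ccccc1)C(C)(C)C
F7 | step 7 | (3aS,4S,7aR)-4-hydroxy-6-methyl-5-[(2S)-6-methylhept-5-en-2-yl]-3a,4,7,7a-tetrahydro-1-benzofuran-2(3H)-one | O=C1C[C@H]2[C@H](O)C([C@@H](C)CCC=C(C)C)=C(C)C[C@H]2O1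
F8 | step 7 | (3aS,4S,7aR)-4-hydroxy-5-[(2S)-5-hydroxypentan-2-yl]-6-methyl-3a,4,7,7a-tetrahydro-1-benzofuran-2(3H)-one | O=C1C[C@H]2[C@H](O)C([C@@H](C)CCCO)=C(C)C[C@H]2O1
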